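**Retrosynthetic overview**
1. Target 27 ⇐ diol 26 (acetylation of 3-OH) ⇐ vinyl carbinol 23 + bromobutenolide 24 (C12–C13, B-alkyl Suzuki) ⇐ 9α,11-epoxide 22 ⇐ C9 ketone 20.
2. Ring B of 20 ⇐ aldol condensation (C7–C8) of ethyl ketone 16 ⇐ nitrile 14 (the nitrile carbon is C9) ⇐ bridged lactone 11.
3. Ring A (key step) ⇐ [3+3] union of pseudo-acid chloride 5 (C3–C4–C5 with C6, C7) and bis-silylated β-ketonitrile 8 (C2–C1–C10 with C9, C20), forming C2–C3 and C5–C10.
4. Enabling feature: on ring A the C3 oxygen and the C5–C6 arm are cis-1,3 (both β), so O3 and C7 can be tied as a temporary δ-lactone across C3–C4–C5. The resulting 2-oxabicyclo[3.3.1]nonane fixes C5 and C10 and is cut again by reduction; the C1 carbonyl that activates C2 and C10 is removed in step 7.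
5. Ring order: ring A (step 6, with the temporary lactone ring), then ring B (step 10); the butenolide ring is brought in intact (step 15).

Key step: step 6

Remark: atoms are numbered as in labdanes (C1–C10 decalin, C11–C12 chain, C13–C16 butenolide, C17 on C8, C18/C19 on C4, C20 on C10); 6 is taken as purchasable (otherwise one Claisen acylation of propanenitrile with ethyl acetate).

**Step 1**
Reactants: 1 4,4-dimethylcyclopent-2-en-1-one
Product: 2 [(3,3-dimethylcyclopenta-1,4-dien-1-yl)oxy]trimethylsilane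
Conditions: LiN(iPr)2, THF, −78 °C; Me3SiCl, −78 °C → rt
Reagents that add atoms: chlorotrimethylsilane, C[Si](C)(C)Cl
Why: Kinetic deprotonation can only take place at the α′-CH2 (the γ position is quaternary), and O-silylation of the cross-conjugated enolate should give the 2-silyloxy diene (silyl enol ether formation).

**Step 2**
Reactants: 2 [(3,3-dimethylcyclopenta-1,4-dien-1-yl)oxy]trimethylsilane
Product: 4 6-hydroxy-5,5-dimethyl-5,6-dihydro-2H-pyran-2-one (lactol form of (2Z)-4,4-dimethyl-5-oxopent-2-enoic acid), via methoxy hydroperoxide 3 (not isolated)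
Conditions: O3 (1 equiv), CH2Cl2/MeOH, −78 °C; Me2S, −78 °C → rt; H2O
Reagents that add atoms: ozone, [O-][O+]=O
Why: Ozonolysis with reductive work-up should cleave only the electron-rich silyl enol ether double bond, giving the C7 acid and the C3 aldehyde on a double bond that stays Z because it was held in the five-membered ring, so the product closes to the lactol.

**Step 3**
Reactants: 4 6-hydroxy-5,5-dimethyl-5,6-dihydro-2H-pyran-2-one
Product: 5 6-chloro-5,5-dimethyl-5,6-dihydro-2H-pyran-2-one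
Conditions: SOCl2, DMF (cat.), CH2Cl2, 40 °C; evaporation, used crude
Reagents that add atoms: thionyl chloride, O=S(Cl)Cl
Why: Thionyl chloride should convert the ring-chain tautomeric cis aldehyde acid into its cyclic pseudo-acid chloride (an α-chloroalkyl ester), the usual outcome for cis-oxo acids.

**Step 4**
Reactants: 6 2-methyl-3-oxobutanenitrile
Product: 7 2-methyl-3-[(trimethylsilyl)oxy]but-2-enenitrile (E/Z mixture)
Conditions: Me3SiCl, Et3N, CH2Cl2, 0 °C → rt
Reagents that add atoms: chlorotrimethylsilane, C[Si](C)(C)Cl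
Why: O-silylation of the enol form of the β-ketonitrile (silyl enol ether formation) masks the acidic C10–H and leaves the C2 methyl group as the only acidic site.

**Step 5**
Reactants: 7 2-methyl-3-[(trimethylsilyl)oxy]but-2-enenitrile
Product: 8 N-[tert-butyl(dimethyl)silyl]-2-methyl-3-[(trimethylsilyl)oxy]buta-1,3-dien-1-imine
Conditions: LiN(iPr)2, THF, −78 °C; tBuMe2SiCl, −78 → 0 °C; pentane, filtration
Reagents that add atoms: tert-butyl(chloro)dimethylsilane, CC(C)(C)[Si](C)(C)Cl
Why: γ-Deprotonation at the C2 methyl group gives an anion delocalised onto nitrogen, and a bulky silyl chloride should silylate it on nitrogen (N-silyl vinylketene imine formation), as is usual for nitrile anions with a fully substituted α-carbon.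

**Step 6**
Reactants: 5 6-chloro-5,5-dimethyl-5,6-dihydro-2H-pyran-2-one; 8 N-[tert-butyl(dimethyl)silyl]-2-methyl-3-[(trimethylsilyl)oxy]buta-1,3-dien-1-imine
Product: 11 (1S,5S,6S)-6,9,9-trimethyl-3,7-dioxo-2-oxabicyclo[3.3.1]nonane-6-carbonitrile, via ketene-imine lactone 9 (not isolated), via silyl ketene acetal 10 (not isolated)
Conditions: chiral imidodiphosphorimidate acid (IDPi: two 3,3′-diaryl-1,1′-bi-2-naphthol units on a P–N–P core, N-triflyl; 3 mol %; antipode to be selected for the 3S series), toluene, −60 → −20 °C; aq. NaHCO3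
Reagents that add atoms: none
Why: Proposed new method: a silylium ion paired with the confined chiral imidodiphosphorimidate anion should take chloride from 5, the terminal enol-silane carbon of 8 should add to the resulting cyclic acyloxycarbenium ion (C2–C3, giving 9), and the silylium ion set free should then activate the enoate of the lactone for an intramolecular Mukaiyama–Michael addition of the N-silyl ketene imine carbon (C5–C10, giving 10), a formal [3+3] annulation. The closest known reaction types are silylium-imidodiphosphorimidate-catalysed additions of enol silanes to cyclic oxocarbenium ions from lactol esters, Mukaiyama–Michael additions to enoates, Lewis-acid α-acyloxyalkylation of enol silanes by α-chloroalkyl esters and [3+3] cyclisations of 1,3-bis(silyl enol ethers). Ring A closes 6-exo-trig onto C5 while the lactone is in place, so that a 2-oxabicyclo[3.3.1]nonane forms. C3 is set by the chiral counter-anion at the first bond; C5 is set by the tether, because C10 can reach C5 only on the lactone face that carries C2 (O3 and C6 cis); C10 is set because in the bridged chair the site anti to C6 is 1,3-diaxial to a C4 methyl and should be taken by the slim nitrile, leaving C20 equatorial. The step needs attack through the terminal and not the ketene-imine carbon in the first event (secured by the neopentyl-hindered cation and the fully substituted C10), exocyclic ionisation (secured by chloride as the leaving group) and no aromatisation or β-elimination (blocked by the quaternary C4 and C10 and the non-basic medium).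

**Step 7**
Reactants: 11 (1S,5S,6S)-6,9,9-trimethyl-3,7-dioxo-2-oxabicyclo[3.3.1]nonane-6-carbonitrile
Product: 13 (1S,5R,6S)-6,9,9-trimethyl-3-oxo-2-oxabicyclo[3.3.1]nonane-6-carbonitrile, via tosylhydrazone 12 (not isolated)
Conditions: TsNHNH2, 4 Å sieves, CHCl3, 50 °C; catecholborane, 0 °C → rt; NaOAc·3H2O, 60 °C
Reagents that add atoms: none
Why: Caglioti-type reduction (hydride transfer from catecholborane to the tosylhydrazone, then loss of sulfinate and N2) should turn C1=O into CH2 under non-basic conditions that spare the β-acyloxy group, the lactone and the nitrile.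

**Step 8**
Reactants: 13 (1S,5R,6S)-6,9,9-trimethyl-3-oxo-2-oxabicyclo[3.3.1]nonane-6-carbonitrile
Product: 14 (1S,2R,4S)-4-hydroxy-2-(2-hydroxyethyl)-1,3,3-trimethylcyclohexane-1-carbonitrile
Conditions: LiBH4, THF, 0 °C → rt; aq. NH4Cl
Reagents that add atoms: none
Why: LiBH4 reduces lactones but not nitriles (chemoselective hydride reduction); with the bridge cut, ring A should flip to the chair with O3, C6 and C9 equatorial and C20 axial, as in the target.

**Step 9**
Reactants: 14 (1S,2R,4S)-4-hydroxy-2-(2-hydroxyethyl)-1,3,3-trimethylcyclohexane-1-carbonitrile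
Product: 16 1-[(1S,2S,4S)-4-hydroxy-2-(2-hydroxyethyl)-1,3,3-trimethylcyclohexyl]propan-1-one, via ketimine 15 (not isolated)
Conditions: EtLi (5 equiv), Et2O/THF, 0 °C → rt; 2 M HCl, THF, rt
Reagents that add atoms: ethyllithium, [Li]CC; water, O
Why: Organolithium addition to a nitrile without α-hydrogen stops at the N-lithio ketimine, and its hydrolysis gives the ethyl ketone that brings in C8 and C17.

**Step 10**
Reactants: 16 1-[(1S,2S,4S)-4-hydroxy-2-(2-hydroxyethyl)-1,3,3-trimethylcyclohexyl]propan-1-one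
Product: 18 (4aS,6S,8aS)-6-hydroxy-2,5,5,8a-tetramethyl-4a,5,6,7,8,8a-hexahydronaphthalen-1(4H)-one, via keto aldehyde 17 (not isolated)
Conditions: TEMPO (10 mol %), PhI(OAc)2 (1.05 equiv), CH2Cl2, rt; then KOH, MeOH, rt → 40 °C
Reagents that add atoms: none
Why: Oxoammonium (TEMPO) oxidation is selective for the primary alcohol, and base then effects the intramolecular aldol condensation of the 1,5-keto aldehyde (the ring-closing half of a Robinson annulation), in which the trans-diequatorial C6 and C9 arms can only give the trans-fused ring B.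

**Step 11**
Reactants: 18 (4aS,6S,8aS)-6-hydroxy-2,5,5,8a-tetramethyl-4a,5,6,7,8,8a-hexahydronaphthalen-1(4H)-one
Product: 20 (2R,4aS,6S,8aS)-6-hydroxy-2,5,5,8a-tetramethyloctahydronaphthalen-1(2H)-one, via 8-epi ketone 19 (not isolated)
Conditions: H2 (1 atm), Pd/C, EtOAc, rt; filtration; NaOMe, MeOH, rt
Reagents that add atoms: none
Why: Heterogeneous hydrogenation saturates C7=C8, and methoxide equilibration through the C9 enolate should leave C17 equatorial (8α), since the 8β epimer has a 1,3-diaxial contact with C20.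

**Step 12**
Reactants: 20 (2R,4aS,6S,8aS)-6-hydroxy-2,5,5,8a-tetramethyloctahydronaphthalen-1(2H)-one
Product: 21 (2S,4aS,6R,8aR)-1,1,4a,6-tetramethyl-5-methylidenedecahydronaphthalen-2-ol
Conditions: Ph3PCH3Br, KOtBu (4 equiv each), toluene, 100 °C
Reagents that add atoms: methyltriphenylphosphonium bromide, C[P+](c1ccccc1)(c1ccccc1)c1ccccc1.[Br-]
Why: Wittig methylenation with a potassium alkoxide base in hot toluene is the standard answer to hindered, enolisable ketones; C8 is already the thermodynamic epimer and the 3-alkoxide is a spectator.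

**Step 13**
Reactants: 21 (2S,4aS,6R,8aR)-1,1,4a,6-tetramethyl-5-methylidenedecahydronaphthalen-2-ol
Product: 22 (2S,4aS,5R,6R,8aS)-1,1,4a,6-tetramethyloctahydro-2H-spiro[naphthalene-5,2′-oxiran]-2-ol (9α,11-epoxide)
Conditions: mCPBA, NaHCO3, CH2Cl2, 0 °C
Reagents that add atoms: 3-chloroperoxybenzoic acid, OOC(=O)c1cccc(Cl)c1
Why: Prilezhaev epoxidation should occur on the α face of the exocyclic alkene, anti to the axial C20 on the neighbouring carbon, which places the oxygen α (axial) and C11 β (equatorial) at C9.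

**Step 14**
Reactants: 22 (2S,4aS,5R,6R,8aS)-1,1,4a,6-tetramethyloctahydro-2H-spiro[naphthalene-5,2′-oxiran]-2-ol
Product: 23 (1R,2R,4aS,6S,8aS)-1-ethenyl-2,5,5,8a-tetramethyldecahydronaphthalene-1,6-diol
Conditions: Me3SI, nBuLi (4 equiv each), THF, −10 °C → rt
Reagents that add atoms: trimethylsulfonium iodide, C[S+](C)C.[I-]
Why: Corey–Chaykovsky-type homologation: the sulfonium ylide opens the epoxide at the primary C11 and the betaine eliminates dimethyl sulfide, giving the one-carbon-extended allylic alcohol with the C9–O bond and its configuration untouched.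

**Step 15**
Reactants: 23 (1R,2R,4aS,6S,8aS)-1-ethenyl-2,5,5,8a-tetramethyldecahydronaphthalene-1,6-diol; 24 3-bromofuran-2(5H)-one
Product: 26 3-{2-[(1R,2R,4aS,6S,8aS)-1,6-dihydroxy-2,5,5,8a-tetramethyldecahydronaphthalen-1-yl]ethyl}furan-2(5H)-one, via alkylborane 25 (not isolated)
Conditions: 9-BBN (3 equiv), THF, rt → 50 °C; then 24, PdCl2(dppf) (5 mol %), AsPh3, K3PO4 (aq), DMF, rt
Reagents that add atoms: none
Why: Anti-Markovnikov hydroboration places boron on C12, and B-alkyl Suzuki–Miyaura coupling with the α-bromo enoate carbon of 24 forms C12–C13 with the butenolide already in place and both hydroxyls free.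

**Step 16**
Reactants: 26 3-{2-[(1R,2R,4aS,6S,8aS)-1,6-dihydroxy-2,5,5,8a-tetramethyldecahydronaphthalen-1-yl]ethyl}furan-2(5H)-one
Product: 27 (2S,4aS,5R,6R,8aS)-5-hydroxy-1,1,4a,6-tetramethyl-5-[2-(2-oxo-2,5-dihydrofuran-3-yl)ethyl]decahydronaphthalen-2-yl acetate (target)
Conditions: Ac2O, pyridine, DMAP (cat.), CH2Cl2, 0 °C → rt
Reagents that add atoms: acetic anhydride, CC(=O)OC(C)=O
Why: Chemoselective esterification: the secondary equatorial 3-OH should be acetylated while the hindered tertiary axial 9-OH stays free.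

**Compound list**
1 | 4,4-dimethylcyclopent-2-en-1-one | CC1(C)CC(=O)C=C1 | starting material
2 | [(3,3-dimethylcyclopenta-1,4-dien-1-yl)oxy]trimethylsilane | C[Si](C)(C)OC1=CC(C)(C)C=C1 | intermediate
3 | trimethylsilyl (2Z)-5-hydroperoxy-5-methoxy-4,4-dimethylpent-2-enoate | C[Si](C)(C)OC(=O)/C=C\C(C)(C)C(OC)OO | intermediate
4 | 6-hydroxy-5,5-dimethyl-5,6-dihydro-2H-pyran-2-one (racemic lactol) | OC1OC(=O)C=CC1(C)C | intermediate
5 | 6-chloro-5,5-dimethyl-5,6-dihydro-2H-pyran-2-one (racemic) | ClC1OC(=O)C=CC1(C)C | intermediate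
6 | 2-methyl-3-oxobutanenitrile | CC(=O)C(C)C#N | starting material
7 | 2-methyl-3-[(trimethylsilyl)oxy]but-2-enenitrile (E/Z mixture) | CC(O[Si](C)(C)C)=C(C)C#N | intermediate
8 | N-[tert-butyl(dimethyl)silyl]-2-methyl-3-[(trimethylsilyl)oxy]buta-1,3-dien-1-imine | C=C(O[Si](C)(C)C)C(C)=C=N[Si](C)(C)C(C)(C)C | intermediate
9 | (6S)-6-{4-[(tert-butyldimethylsilyl)imino]-3-methyl-2-oxobut-3-en-1-yl}-5,5-dimethyl-5,6-dihydro-2H-pyran-2-one | O=C1C=CC(C)(C)[C@H](CC(=O)C(C)=C=N[Si](C)(C)C(C)(C)C)O1 | intermediate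
10 | (1S,5S,6S)-3-[(tert-butyldimethylsilyl)oxy]-6,9,9-trimethyl-7-oxo-2-oxabicyclo[3.3.1]non-3-ene-6-carbonitrile | O1[C@H]2CC(=O)[C@@](C#N)(C)[C@@H](C=C1O[Si](C)(C)C(C)(C)C)C2(C)C | intermediate
11 | (1S,5S,6S)-6,9,9-trimethyl-3,7-dioxo-2-oxabicyclo[3.3.1]nonane-6-carbonitrile | O1[C@H]2CC(=O)[C@@](C#N)(C)[C@@H](CC1=O)C2(C)C | intermediate
12 | C7 4-methylbenzenesulfonylhydrazone of 11 (bicyclic numbering; ring stereocentres as in 11) | O1[C@H]2CC(=NNS(=O)(=O)c3ccc(C)cc3)[C@@](C#N)(C)[C@@H](CC1=O)C2(C)C | intermediate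
13 | (1S,5R,6S)-6,9,9-trimethyl-3-oxo-2-oxabicyclo[3.3.1]nonane-6-carbonitrile | O1[C@H]2CC[C@@](C#N)(C)[C@@H](CC1=O)C2(C)C | intermediate
14 | (1S,2R,4S)-4-hydroxy-2-(2-hydroxyethyl)-1,3,3-trimethylcyclohexane-1-carbonitrile | O[C@H]1CC[C@@](C#N)(C)[C@@H](CCO)C1(C)C | intermediate
15 | 1-[(1S,2R,4S)-4-hydroxy-2-(2-hydroxyethyl)-1,3,3-trimethylcyclohexyl]propan-1-imine | O[C@H]1CC[C@@](C(=N)CC)(C)[C@@H](CCO)C1(C)C | intermediate
16 | 1-[(1S,2S,4S)-4-hydroxy-2-(2-hydroxyethyl)-1,3,3-trimethylcyclohexyl]propan-1-one | O[C@H]1CC[C@@](C(=O)CC)(C)[C@@H](CCO)C1(C)C | intermediate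
17 | 2-[(1S,2S,5S)-5-hydroxy-2,6,6-trimethyl-2-propanoylcyclohexyl]acetaldehyde | O[C@H]1CC[C@@](C(=O)CC)(C)[C@@H](CC=O)C1(C)C | intermediate
18 | (4aS,6S,8aS)-6-hydroxy-2,5,5,8a-tetramethyl-4a,5,6,7,8,8a-hexahydronaphthalen-1(4H)-one | O[C@H]1CC[C@@]2(C)[C@@H](CC=C(C)C2=O)C1(C)C | intermediate
19 | (2S,4aS,6S,8aS)-6-hydroxy-2,5,5,8a-tetramethyloctahydronaphthalen-1(2H)-one (8β-methyl epimer) | O[C@H]1CC[C@@]2(C)[C@@H](CC[C@H](C)C2=O)C1(C)C | intermediate
20 | (2R,4aS,6S,8aS)-6-hydroxy-2,5,5,8a-tetramethyloctahydronaphthalen-1(2H)-one | O[C@H]1CC[C@@]2(C)[C@@H](CC[C@@H](C)C2=O)C1(C)C | intermediate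
21 | (2S,4aS,6R,8aR)-1,1,4a,6-tetramethyl-5-methylidenedecahydronaphthalen-2-ol | O[C@H]1CC[C@@]2(C)[C@@H](CC[C@@H](C)C2=C)C1(C)C | intermediate
22 | (2S,4aS,5R,6R,8aS)-1,1,4a,6-tetramethyloctahydro-2H-spiro[naphthalene-5,2′-oxiran]-2-ol | O[C@H]1CC[C@@]2(C)[C@@H](CC[C@@H](C)[C@]2(O3)C3)C1(C)C | intermediate
23 | (1R,2R,4aS,6S,8aS)-1-ethenyl-2,5,5,8a-tetramethyldecahydronaphthalene-1,6-diol | O[C@H]1CC[C@@]2(C)[C@@H](CC[C@@H](C)[C@]2(O)C=C)C1(C)C | intermediate
24 | 3-bromofuran-2(5H)-one | O=C1OCC=C1Br | starting material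
25 | 9-{2-[(1R,2R,4aS,6S,8aS)-1,6-dihydroxy-2,5,5,8a-tetramethyldecahydronaphthalen-1-yl]ethyl}-9-borabicyclo[3.3.1]nonane | O[C@H]1CC[C@@]2(C)[C@@H](CC[C@@H](C)[C@]2(O)CCB2C3CCCC2CCC3)C1(C)C | intermediate
26 | 3-{2-[(1R,2R,4aS,6S,8aS)-1,6-dihydroxy-2,5,5,8a-tetramethyldecahydronaphthalen-1-yl]ethyl}furan-2(5H)-one | O[C@H]1CC[C@@]2(C)[C@@H](CC[C@@H](C)[C@]2(O)CCC2=CCOC2=O)C1(C)C | intermediate
27 | (2S,4aS,5R,6R,8aS)-5-hydroxy-1,1,4a,6-tetramethyl-5-[2-(2-oxo-2,5-dihydrofuran-3-yl)ethyl]decahydronaphthalen-2-yl acetate | CC(=O)O[C@H]1CC[C@@]2(C)[C@@H](CC[C@@H](C)[C@]2(O)CCC2=CCOC2=O)C1(C)C | target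

**Step count and risks**
Total step count: 16. Longest linear sequence: 14 steps (steps 1–3 and 6–16).

Steps most likely to fail:

Step 6. What may go wrong: ionisation by loss of the ring carboxylate instead of chloride, first attack through the ketene-imine carbon, poor facial discrimination by the ion pair, or protodesilylation of the ketene imine before ring closure. The fallback sets out from 4 and 8, comes back at 11, and makes the two bonds one after the other with known chemistry. Lactol 4 would be O-methylated on its open-chain carboxylate (MeI, K2CO3, DMF) to methyl (2Z)-4,4-dimethyl-5-oxopent-2-enoate F1. A Ti(OiPr)4/1,1′-bi-2-naphthol-catalysed aldol addition of 8 to F1 (the established catalytic asymmetric aldol of 1,3-bis(silyl enol ethers)), followed by CF3CO2H desilylation, should give methyl (2Z,5S)-8-cyano-5-hydroxy-4,4-dimethyl-7-oxonon-2-enoate F2. Pyridinium 4-methylbenzenesulfonate in toluene at 60 °C should lactonise it to 4-[(2S)-3,3-dimethyl-6-oxo-3,6-dihydro-2H-pyran-2-yl]-2-methyl-3-oxobutanenitrile F3, and catalytic DBU in CH2Cl2 at 0 °C should close ring A by the same intramolecular Michael addition to give 11.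

Step 7. What may go wrong: slow hydrazone formation at the carbonyl next to the quaternary carbon, loss of the lactone oxygen by β-elimination, or attack of the hydrazone nitrogen on the neighbouring nitrile. The fallback sets out from 11, comes back at 13, and removes the oxygen by a radical path. NaBH4 in MeOH at 0 °C should give 7-hydroxy-6,9,9-trimethyl-3-oxo-2-oxabicyclo[3.3.1]nonane-6-carbonitrile F4, and 1,1′-thiocarbonyldiimidazole with DMAP should convert it into O-(6-cyano-6,9,9-trimethyl-3-oxo-2-oxabicyclo[3.3.1]nonan-7-yl) 1H-imidazole-1-carbothioate F5. Bu3SnH/AIBN in toluene at 100 °C (Barton–McCombie deoxygenation) should then give 13.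

Step 15. What may go wrong: slow transmetalation and protodeboronation of the hindered, hydroxyl-coordinated alkylborane, and base-induced opening or double-bond migration of the bromobutenolide. The fallback sets out from 23, comes back at 26, and builds the butenolide by enolate alkylation. Hydroboration–oxidation (9-BBN; NaBO3) should give (1R,2R,4aS,6S,8aS)-1-(2-hydroxyethyl)-2,5,5,8a-tetramethyldecahydronaphthalene-1,6-diol F6, and I2/PPh3/imidazole should convert the primary alcohol into (1R,2R,4aS,6S,8aS)-1-(2-iodoethyl)-2,5,5,8a-tetramethyldecahydronaphthalene-1,6-diol F7. Alkylation of excess lithium enolate of 3-(phenylsulfanyl)dihydrofuran-2(3H)-one (LiN(iPr)2, THF/DMPU) should give 3-{2-[(1R,2R,4aS,6S,8aS)-1,6-dihydroxy-2,5,5,8a-tetramethyldecahydronaphthalen-1-yl]ethyl}-3-(phenylsulfanyl)dihydrofuran-2(3H)-one F8. mCPBA at −78 °C should oxidise it to the corresponding 3-(phenylsulfinyl) lactone F9, and thermal syn-elimination of the sulfoxide (toluene, 110 °C) should give 26.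

**Further compounds**
F1 | step 6 | methyl (2Z)-4,4-dimethyl-5-oxopent-2-enoate | COC(=O)/C=C\C(C)(C)C=O
F2 | step 6 | methyl (2Z,5S)-8-cyano-5-hydroxy-4,4-dimethyl-7-oxonon-2-enoate | COC(=O)/C=C\C(C)(C)[C@@H](O)CC(=O)C(C)C#N
F3 | step 6 | 4-[(2S)-3,3-dimethyl-6-oxo-3,6-dihydro-2H-pyran-2-yl]-2-methyl-3-oxobutanenitrile | O=C1C=CC(C)(C)[C@H](CC(=O)C(C)C#N)O1
F4 | step 7 | 7-hydroxy-6,9,9-trimethyl-3-oxo-2-oxabicyclo[3.3.1]nonane-6-carbonitrile (ring stereocentres as in 11) | O1[C@H]2CC(O)[C@@](C#N)(C)[C@@H](CC1=O)C2(C)C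
F5 | step 7 | O-(6-cyano-6,9,9-trimethyl-3-oxo-2-oxabicyclo[3.3.1]nonan-7-yl) 1H-imidazole-1-carbothioate (ring stereocentres as in 11) | O1[C@H]2CC(OC(=S)n3ccnc3)[C@@](C#N)(C)[C@@H](CC1=O)C2(C)C
F6 | step 15 | (1R,2R,4aS,6S,8aS)-1-(2-hydroxyethyl)-2,5,5,8a-tetramethyldecahydronaphthalene-1,6-diol | O[C@H]1CC[C@@]2(C)[C@@H](CC[C@@H](C)[C@]2(O)CCO)C1(C)C
F7 | step 15 | (1R,2R,4aS,6S,8aS)-1-(2-iodoethyl)-2,5,5,8a-tetramethyldecahydronaphthalene-1,6-diol | O[C@H]1CC[C@@]2(C)[C@@H](CC[C@@H](C)[C@]2(O)CCI)C1(C)C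
F8 | step 15 | 3-{2-[(1R,2R,4aS,6S,8aS)-1,6-dihydroxy-2,5,5,8a-tetramethyldecahydronaphthalen-1-yl]ethyl}-3-(phenylsulfanyl)dihydrofuran-2(3H)-one | O[C@H]1CC[C@@]2(C)[C@@H](CC[C@@H](C)[C@]2(O)CCC2(Sc3ccccc3)CCOC2=O)C1(C)C
F9 | step 15 | 3-{2-[(1R,2R,4aS,6S,8aS)-1,6-dihydroxy-2,5,5,8a-tetramethyldecahydronaphthalen-1-yl]ethyl}-3-(phenylsulfinyl)dihydrofuran-2(3H)-one | O[C@H]1CC[C@@]2(C)[C@@H](CC[C@@H](C)[C@]2(O)CCC2(S(=O)c3ccccc3)CCOC2=O)C1(C)C
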